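**Retrosynthetic overview**
- The 14-membered carbocycle is closed last, at C12–C13, by an intramolecular Nozaki–Hiyama–Kishi reaction of an alkenyl iodide with an aldehyde; only a C7 silyl ether is removed afterwards.
- The α-methylene ε-lactone is formed before the macrocycle: the C17 acid opens a (4R,5R)-epoxide 7-exo at C4 with inversion, and the freed C5 hydroxyl is acetylated; the epoxide comes from Shi epoxidation of the E-C4=C5 olefin.
- The open chain comes from a Negishi sp3–sp2 coupling at C3–C4 of fragment A (C13–C3 plus the C15–C17 acrylate; C1 from (R)-carvone) with fragment BC (C4–C12).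
- Fragment BC comes from a Z-selective Wittig reaction at C8=C9 between fragment B (α-silyloxy methyl ketone, C7 from methyl (R)-glycidate) and fragment C (ylide from pent-3-yn-1-ol).
- Ring order: oxepan-2-one first (step 23), carbocycle second (step 26).

Locants (cembrane-type, used throughout): C1 = ring CH bonded to acrylate carbon C15 (C16 = CH2, C17 = C=O); C4 = O–C(CH3); C5 = CHOAc; C7 and C13 = CHOH; C8=C9 is Z; C11=C12 is E. The target is (1S,4S,5R,7R,13R).

**Fragment A**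

Step 1
Reactants: 1 (R)-(−)-carvone, (5R)-2-methyl-5-(prop-1-en-2-yl)cyclohex-2-en-1-one
Product: 2 (1R,4R,6R)-1-methyl-4-(prop-1-en-2-yl)-7-oxabicyclo[4.1.0]heptan-2-one
Conditions: H2O2 (30% aq.), NaOH (cat.), MeOH, 0 °C
Reagents that add atoms: hydrogen peroxide, OO
Why: Weitz–Scheffer nucleophilic epoxidation touches only the enone (trans to the isopropenyl group); the two new centres are erased in step 2 and the carvone stereocentre (later C1) is untouched.

Step 2
Reactants: 2 (1R,4R,6R)-1-methyl-4-(prop-1-en-2-yl)-7-oxabicyclo[4.1.0]heptan-2-one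
Product: 3 (3R)-5-oxo-3-(prop-1-en-2-yl)pentanoic acid
Conditions: H5IO6 (2.5 equiv), THF/H2O, 0 °C → rt
Reagents that add atoms: periodic acid, OI(O)(O)(O)(O)=O; water, O
Why: acid-mediated hydration of the epoxy ketone, then Malaprade cleavage of the diol and of the resulting 1,2-diketone, removes the C(CH3) carbon as acetic acid and leaves distinct CHO and CO2H ends.

Step 3
Reactants: 3 (3R)-5-oxo-3-(prop-1-en-2-yl)pentanoic acid
Product: 4 methyl (3R)-5,5-dimethoxy-3-(prop-1-en-2-yl)pentanoate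
Conditions: HC(OMe)3, MeOH, TsOH (cat.), rt
Reagents that add atoms: trimethyl orthoformate, COC(OC)OC; methanol, CO
Why: Fischer esterification and acetalization in one operation mask the future C13 aldehyde and leave the future C3 carbon as an ester.

Step 4
Reactants: 4 methyl (3R)-5,5-dimethoxy-3-(prop-1-en-2-yl)pentanoate
Product: 5 (3S)-5,5-dimethoxy-3-(prop-1-en-2-yl)pentan-1-ol
Conditions: LiAlH4, Et2O, 0 °C
Reagents that add atoms: none
Why: hydride reduction of the ester; acetal and isopropenyl group are inert (the descriptor changes only through CIP priorities).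

Step 5
Reactants: 5 (3S)-5,5-dimethoxy-3-(prop-1-en-2-yl)pentan-1-ol
Product: 6 (3R)-5-iodo-1,1-dimethoxy-3-(prop-1-en-2-yl)pentane
Conditions: I2, PPh3, imidazole, CH2Cl2, 0 °C → rt
Reagents that add atoms: iodine, II
Why: Appel-type (Garegg–Samuelsson) iodination of the primary alcohol under buffered conditions that spare the acetal.

Step 6
Reactants: 6 (3R)-5-iodo-1,1-dimethoxy-3-(prop-1-en-2-yl)pentane
Product: 8 2-[(3R)-5-iodo-1,1-dimethoxypentan-3-yl]prop-2-enal, via allylic alcohol 7 (not isolated)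
Conditions: SeO2 (0.3 equiv), t-BuOOH, CH2Cl2, rt; then MnO2, CH2Cl2, rt
Reagents that add atoms: tert-butyl hydroperoxide, CC(C)(C)OO
Why: Sharpless–Umbreit allylic oxidation (ene reaction then 2,3-shift) attacks the methyl of the only olefin, and MnO2 takes the allylic alcohol to the enal.

Step 7
Reactants: 8 2-[(3R)-5-iodo-1,1-dimethoxypentan-3-yl]prop-2-enal
Product: 9 2-[(3R)-5-iodo-1,1-dimethoxypentan-3-yl]prop-2-enoic acid
Conditions: NaClO2, NaH2PO4, 2-methylbut-2-ene, t-BuOH/H2O, 0 °C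
Reagents that add atoms: sodium chlorite, [Na+].[O-]Cl=O
Why: Pinnick oxidation converts the enal to the acrylic acid without touching the olefin, iodide or (briefly exposed) acetal.

Step 8
Reactants: 9 2-[(3R)-5-iodo-1,1-dimethoxypentan-3-yl]prop-2-enoic acid
Product: 10 methyl 2-[(3R)-5-iodo-1,1-dimethoxypentan-3-yl]prop-2-enoate (fragment A)
Conditions: Me3SiCHN2, MeOH/toluene, 0 °C
Reagents that add atoms: (trimethylsilyl)diazomethane, C[Si](C)(C)C=[N+]=[N-]
Why: neutral diazoalkane esterification avoids a carboxylate that could displace the primary iodide.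

**Fragment B**

Step 9
Reactants: 11 methyl (2R)-oxirane-2-carboxylate (methyl (R)-glycidate)
Product: 12 methyl (2R)-2-hydroxyhex-4-ynoate
Conditions: 1-propynyllithium, BF3·OEt2, THF, −78 °C
Reagents that add atoms: 1-propynyllithium, [Li]C#CC
Why: Yamaguchi–Hirao alkynylation opens the epoxide at its CH2 terminus, so the C2 centre (later C7, R) is carried over unchanged.

Step 10
Reactants: 12 methyl (2R)-2-hydroxyhex-4-ynoate
Product: 13 methyl (2R)-2-[(tert-butyldimethylsilyl)oxy]hex-4-ynoate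
Conditions: TBSCl, imidazole, DMF, rt
Reagents that add atoms: tert-butyldimethylsilyl chloride, CC(C)(C)[Si](C)(C)Cl
Why: standard silylation; the silyl ether later steers the Wittig geometry and blocks C7–OH participation.

Step 11
Reactants: 13 methyl (2R)-2-[(tert-butyldimethylsilyl)oxy]hex-4-ynoate
Product: 15 methyl (2R,4E)-2-[(tert-butyldimethylsilyl)oxy]-5-iodohex-4-enoate, via alkenylzirconocene 14 (not isolated)
Conditions: Cp2Zr(H)Cl (1.5 equiv), THF, rt → 40 °C; then I2, 0 °C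
Reagents that add atoms: iodine, II
Why: Schwartz hydrozirconation adds syn with zirconium at the less hindered, methyl-bearing carbon, and iodinolysis with retention gives the E-2-iodoalkene; the ester reacts much more slowly than the alkyne.

Step 12
Reactants: 15 methyl (2R,4E)-2-[(tert-butyldimethylsilyl)oxy]-5-iodohex-4-enoate
Product: 16 (2R,4E)-2-[(tert-butyldimethylsilyl)oxy]-5-iodo-N-methoxy-N-methylhex-4-enamide
Conditions: MeNH(OMe)·HCl, i-PrMgCl, THF, −20 °C
Reagents that add atoms: N,O-dimethylhydroxylamine hydrochloride, CNOC.Cl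
Why: the magnesium amide converts the ester directly to the Weinreb amide at low temperature without epimerizing the α-silyloxy centre.

Step 13
Reactants: 16 (2R,4E)-2-[(tert-butyldimethylsilyl)oxy]-5-iodo-N-methoxy-N-methylhex-4-enamide
Product: 17 (3R,5E)-3-[(tert-butyldimethylsilyl)oxy]-6-iodohept-5-en-2-one (fragment B)
Conditions: MeMgBr, THF, 0 °C
Reagents that add atoms: methylmagnesium bromide, C[Mg]Br
Why: Weinreb ketone synthesis stops at the methyl ketone through the stable chelate; the alkenyl iodide is inert.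

**Fragment C**

Step 14
Reactants: 18 pent-3-yn-1-ol
Product: 20 (3E)-4-iodopent-3-en-1-ol, via zirconated alkoxide 19 (not isolated)
Conditions: Cp2Zr(H)Cl (2.2 equiv), THF, rt; then I2, 0 °C
Reagents that add atoms: iodine, II
Why: same syn hydrozirconation and iodinolysis as step 11 (first equivalent consumed by the OH) places iodine on the methyl-bearing carbon with E geometry.

Step 15
Reactants: 20 (3E)-4-iodopent-3-en-1-ol
Product: 23 (3E)-4-(trimethylsilyl)pent-3-en-1-ol, via dilithio species 21 (not isolated), via bis-silyl ether 22 (not isolated)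
Conditions: MeLi (1 equiv), Et2O, −78 °C; t-BuLi (2 equiv), −78 °C; Me3SiCl, −78 °C → rt; then K2CO3 (cat.), MeOH, rt
Reagents that add atoms: chlorotrimethylsilane, C[Si](C)(C)Cl
Why: lithium–iodine exchange and C-silylation both proceed with retention, masking the future C12 iodide as an alkenylsilane that is inert to palladium; the O-silyl group is removed by methanolysis.

Step 16
Reactants: 23 (3E)-4-(trimethylsilyl)pent-3-en-1-ol
Product: 24 [(2E)-5-iodopent-2-en-2-yl]trimethylsilane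
Conditions: I2, PPh3, imidazole, CH2Cl2, 0 °C
Reagents that add atoms: iodine, II
Why: Appel-type iodination of the primary alcohol; the unactivated alkenylsilane is not attacked under these conditions.

Step 17
Reactants: 24 [(2E)-5-iodopent-2-en-2-yl]trimethylsilane
Product: 25 triphenyl[(3E)-4-(trimethylsilyl)pent-3-en-1-yl]phosphonium iodide (fragment C)
Conditions: PPh3, MeCN, reflux
Reagents that add atoms: triphenylphosphine, c1ccc(cc1)P(c1ccccc1)c1ccccc1
Why: SN2 quaternization of the primary iodide.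

**Assembly and end-game**

Step 18
Reactants: 25 triphenyl[(3E)-4-(trimethylsilyl)pent-3-en-1-yl]phosphonium iodide; 17 (3R,5E)-3-[(tert-butyldimethylsilyl)oxy]-6-iodohept-5-en-2-one
Product: 27 tert-butyl{[(2E,5R,6Z,9E)-2-iodo-6-methyl-10-(trimethylsilyl)undeca-2,6,9-trien-5-yl]oxy}dimethylsilane (fragment BC), via phosphorus ylide 26 (not isolated)
Conditions: NaN(SiMe3)2, THF, −78 °C; then 17, −78 °C → rt
Reagents that add atoms: none
Why: Wittig olefination of an α-oxygenated methyl ketone with a non-stabilized ylide is Z-selective (Still's α-alkoxy ketone effect), giving the C8=C9 olefin with C7 and C10 cis and the skipped diene without a β,γ-unsaturated aldehyde.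

Step 19
Reactants: 10 methyl 2-[(3R)-5-iodo-1,1-dimethoxypentan-3-yl]prop-2-enoate; 27 tert-butyl{[(2E,5R,6Z,9E)-2-iodo-6-methyl-10-(trimethylsilyl)undeca-2,6,9-trien-5-yl]oxy}dimethylsilane
Product: 29 methyl 2-[(3S,6E,9R,10Z,13E)-9-[(tert-butyldimethylsilyl)oxy]-1,1-dimethoxy-6,10-dimethyl-14-(trimethylsilyl)pentadeca-6,10,13-trien-3-yl]prop-2-enoate, via alkylzinc iodide 28 (not isolated)
Conditions: Zn dust (activated with 1,2-dibromoethane and Me3SiCl), LiCl, THF, 35 °C; then 27, PdCl2(dppf) (5 mol%), THF/DMA, rt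
Reagents that add atoms: none
Why: Negishi sp3–sp2 coupling joins C3 to C4 with retention of the E-alkenyl geometry; the alkylzinc tolerates acrylate and acetal, and the alkenylsilane does not react.

Step 20
Reactants: 29 methyl 2-[(3S,6E,9R,10Z,13E)-9-[(tert-butyldimethylsilyl)oxy]-1,1-dimethoxy-6,10-dimethyl-14-(trimethylsilyl)pentadeca-6,10,13-trien-3-yl]prop-2-enoate
Product: 30 methyl 2-[(3S,6E,9R,10Z,13E)-9-[(tert-butyldimethylsilyl)oxy]-14-iodo-1,1-dimethoxy-6,10-dimethylpentadeca-6,10,13-trien-3-yl]prop-2-enoate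
Conditions: N-iodosuccinimide, ClCH2CN/MeCN, 0 °C, dark
Reagents that add atoms: N-iodosuccinimide, O=C1CCC(=O)N1I
Why: ipso-iododesilylation (β-silyl cation stabilization) exchanges silicon for iodine with retention of the E geometry, faster than iodonium chemistry at the other olefins.

Step 21
Reactants: 30 methyl 2-[(3S,6E,9R,10Z,13E)-9-[(tert-butyldimethylsilyl)oxy]-14-iodo-1,1-dimethoxy-6,10-dimethylpentadeca-6,10,13-trien-3-yl]prop-2-enoate
Product: 31 methyl 2-[(3S)-5-{(2R,3R)-3-[(2R,3Z,6E)-2-[(tert-butyldimethylsilyl)oxy]-7-iodo-3-methylocta-3,6-dien-1-yl]-2-methyloxiran-2-yl}-1,1-dimethoxypentan-3-yl]prop-2-enoate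
Conditions: D-fructose-derived Shi ketone (1,2:4,5-di-O-isopropylidene-β-D-erythro-2,3-hexodiulo-2,6-pyranose, 30 mol%), KHSO5, K2CO3, Bu4NHSO4, MeCN/CH2(OMe)2/aq. Na2B4O7 buffer (pH 10.5), 0 °C
Reagents that add atoms: potassium peroxymonosulfate, [K+].[O-]S(=O)(=O)OO
Why: Shi asymmetric epoxidation (chiral dioxirane, spiro transition state) gives the (4R,5R)-epoxide of the E-trisubstituted C4=C5 olefin under reagent control; the Z-olefin is deactivated by its allylic silyloxy group, and the alkenyl iodide and acrylate are electron-poor.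

Step 22
Reactants: 31 methyl 2-[(3S)-5-{(2R,3R)-3-[(2R,3Z,6E)-2-[(tert-butyldimethylsilyl)oxy]-7-iodo-3-methylocta-3,6-dien-1-yl]-2-methyloxiran-2-yl}-1,1-dimethoxypentan-3-yl]prop-2-enoate
Product: 32 2-[(3S)-5-{(2R,3R)-3-[(2R,3Z,6E)-2-[(tert-butyldimethylsilyl)oxy]-7-iodo-3-methylocta-3,6-dien-1-yl]-2-methyloxiran-2-yl}-1,1-dimethoxypentan-3-yl]prop-2-enoic acid
Conditions: LiOH, THF/MeOH/H2O, 0 °C → rt; then cold 0.5 M HCl to pH 4
Reagents that add atoms: lithium hydroxide, [Li+].[OH-]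
Why: saponification of the methyl acrylate; the epoxide, silyl ether, acetal and alkenyl iodide are base-stable.

Step 23
Reactants: 32 2-[(3S)-5-{(2R,3R)-3-[(2R,3Z,6E)-2-[(tert-butyldimethylsilyl)oxy]-7-iodo-3-methylocta-3,6-dien-1-yl]-2-methyloxiran-2-yl}-1,1-dimethoxypentan-3-yl]prop-2-enoic acid
Product: 33 (4S,7S)-7-[(1R,3R,4Z,7E)-3-[(tert-butyldimethylsilyl)oxy]-1-hydroxy-8-iodo-4-methylnona-4,7-dien-1-yl]-4-(2,2-dimethoxyethyl)-7-methyl-3-methylideneoxepan-2-one
Conditions: camphorsulfonic acid (0.2 equiv), CH2Cl2 (0.01 M), 0 °C → rt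
Reagents that add atoms: none
Why: acid-catalysed 7-exo-tet opening of the epoxide by the carboxylic acid at the tertiary carbon inverts C4 (to 4S) and keeps the C5–O bond (5R), forming the ε-lactone; the C7 silyl ether blocks competing tetrahydrofuran formation.

Step 24
Reactants: 33 (4S,7S)-7-[(1R,3R,4Z,7E)-3-[(tert-butyldimethylsilyl)oxy]-1-hydroxy-8-iodo-4-methylnona-4,7-dien-1-yl]-4-(2,2-dimethoxyethyl)-7-methyl-3-methylideneoxepan-2-one
Product: 34 (1R,3R,4Z,7E)-3-[(tert-butyldimethylsilyl)oxy]-1-[(4S,7S)-4-(2,2-dimethoxyethyl)-7-methyl-3-methylidene-2-oxooxepan-7-yl]-8-iodo-4-methylnona-4,7-dien-1-yl acetate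
Conditions: Ac2O, DMAP (cat.), pyridine, CH2Cl2, 0 °C → rt
Reagents that add atoms: acetic anhydride, CC(=O)OC(C)=O
Why: acylation of the only free hydroxyl (C5) with retention.

Step 25
Reactants: 34 (1R,3R,4Z,7E)-3-[(tert-butyldimethylsilyl)oxy]-1-[(4S,7S)-4-(2,2-dimethoxyethyl)-7-methyl-3-methylidene-2-oxooxepan-7-yl]-8-iodo-4-methylnona-4,7-dien-1-yl acetate
Product: 35 (1R,3R,4Z,7E)-3-[(tert-butyldimethylsilyl)oxy]-8-iodo-4-methyl-1-[(4S,7S)-7-methyl-3-methylidene-2-oxo-4-(2-oxoethyl)oxepan-7-yl]nona-4,7-dien-1-yl acetate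
Conditions: LiBF4, MeCN/H2O (98:2), rt
Reagents that add atoms: water, O
Why: mild Lewis-acid hydrolysis of the dimethyl acetal frees the C13 aldehyde without touching silyl ether, acetate or lactone.

Step 26
Reactants: 35 (1R,3R,4Z,7E)-3-[(tert-butyldimethylsilyl)oxy]-8-iodo-4-methyl-1-[(4S,7S)-7-methyl-3-methylidene-2-oxo-4-(2-oxoethyl)oxepan-7-yl]nona-4,7-dien-1-yl acetate
Product: 36 (1S,4S,5R,7R,13R,8Z,11E)-5-acetoxy-7-[(tert-butyldimethylsilyl)oxy]-13-hydroxycembra-8,11,15(16)-trien-17,4-olide (C7 silyl ether of the target)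
Conditions: CrCl2 (10 equiv), NiCl2 (0.1 equiv), DMSO/THF (3:1), 2 mM, syringe-pump addition, rt
Reagents that add atoms: none
Why: Nozaki–Hiyama–Kishi macrocyclization adds the alkenylchromium species (E geometry retained) to the aldehyde and closes the 14-membered ring; C13 is set under substrate control that is not predictable, so the 13R epimer is separated and the fallback for this step corrects the other.

Step 27
Reactants: 36 (1S,4S,5R,7R,13R,8Z,11E)-5-acetoxy-7-[(tert-butyldimethylsilyl)oxy]-13-hydroxycembra-8,11,15(16)-trien-17,4-olide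
Product: 37 (1S,4S,5R,7R,13R,8Z,11E)-5-acetoxy-7,13-dihydroxycembra-8,11,15(16)-trien-17,4-olide (CNP0183491.2)
Conditions: HF·pyridine, THF/pyridine, 0 °C → rt
Reagents that add atoms: none
Why: buffered fluoride desilylation frees C7–OH without acetate migration or attack on the α-methylene lactone.

**Compound list**
1 | (R)-(−)-carvone, (5R)-2-methyl-5-(prop-1-en-2-yl)cyclohex-2-en-1-one | CC1=CC[C@H](CC1=O)C(C)=C | starting material
2 | (1R,4R,6R)-1-methyl-4-(prop-1-en-2-yl)-7-oxabicyclo[4.1.0]heptan-2-one | O=C1C[C@H](C(C)=C)C[C@H]2O[C@@]12C | intermediate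
3 | (3R)-5-oxo-3-(prop-1-en-2-yl)pentanoic acid | O=CC[C@H](CC(=O)O)C(C)=C | intermediate
4 | methyl (3R)-5,5-dimethoxy-3-(prop-1-en-2-yl)pentanoate | COC(=O)C[C@@H](CC(OC)OC)C(C)=C | intermediate
5 | (3S)-5,5-dimethoxy-3-(prop-1-en-2-yl)pentan-1-ol | OCC[C@@H](CC(OC)OC)C(C)=C | intermediate
6 | (3R)-5-iodo-1,1-dimethoxy-3-(prop-1-en-2-yl)pentane | ICC[C@@H](CC(OC)OC)C(C)=C | intermediate
7 | 2-[(3R)-5-iodo-1,1-dimethoxypentan-3-yl]prop-2-en-1-ol | ICC[C@@H](CC(OC)OC)C(=C)CO | intermediate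
8 | 2-[(3R)-5-iodo-1,1-dimethoxypentan-3-yl]prop-2-enal | ICC[C@@H](CC(OC)OC)C(=C)C=O | intermediate
9 | 2-[(3R)-5-iodo-1,1-dimethoxypentan-3-yl]prop-2-enoic acid | ICC[C@@H](CC(OC)OC)C(=C)C(=O)O | intermediate
10 | methyl 2-[(3R)-5-iodo-1,1-dimethoxypentan-3-yl]prop-2-enoate (fragment A) | ICC[C@@H](CC(OC)OC)C(=C)C(=O)OC | intermediate
11 | methyl (2R)-oxirane-2-carboxylate | COC(=O)[C@H]1CO1 | starting material
12 | methyl (2R)-2-hydroxyhex-4-ynoate | COC(=O)[C@H](O)CC#CC | intermediate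
13 | methyl (2R)-2-[(tert-butyldimethylsilyl)oxy]hex-4-ynoate | COC(=O)[C@H](O[Si](C)(C)C(C)(C)C)CC#CC | intermediate
14 | chlorobis(cyclopentadienyl)[(2E,5R)-5-[(tert-butyldimethylsilyl)oxy]-6-methoxy-6-oxohex-2-en-2-yl]zirconium | COC(=O)[C@H](O[Si](C)(C)C(C)(C)C)C/C=C(\C)[Zr](Cl)(C1C=CC=C1)C1C=CC=C1 | intermediate
15 | methyl (2R,4E)-2-[(tert-butyldimethylsilyl)oxy]-5-iodohex-4-enoate | COC(=O)[C@H](O[Si](C)(C)C(C)(C)C)C/C=C(\C)I | intermediate
16 | (2R,4E)-2-[(tert-butyldimethylsilyl)oxy]-5-iodo-N-methoxy-N-methylhex-4-enamide | CON(C)C(=O)[C@H](O[Si](C)(C)C(C)(C)C)C/C=C(\C)I | intermediate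
17 | (3R,5E)-3-[(tert-butyldimethylsilyl)oxy]-6-iodohept-5-en-2-one (fragment B) | CC(=O)[C@H](O[Si](C)(C)C(C)(C)C)C/C=C(\C)I | intermediate
18 | pent-3-yn-1-ol | CC#CCCO | starting material
19 | O,C-bis[chlorobis(cyclopentadienyl)zirconio] derivative of (3E)-pent-3-en-1-ol (Zr on O and on C4, trans to C2) | C/C(=C\CCO[Zr](Cl)(C1C=CC=C1)C1C=CC=C1)[Zr](Cl)(C1C=CC=C1)C1C=CC=C1 | intermediate
20 | (3E)-4-iodopent-3-en-1-ol | C/C(I)=C\CCO | intermediate
21 | lithium (3Z)-4-lithiopent-3-en-1-olate (Li trans to C2) | [Li]OCC/C=C(\C)[Li] | intermediate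
22 | trimethyl{[(3E)-4-(trimethylsilyl)pent-3-en-1-yl]oxy}silane | C[Si](C)(C)OCC/C=C(\C)[Si](C)(C)C | intermediate
23 | (3E)-4-(trimethylsilyl)pent-3-en-1-ol | OCC/C=C(\C)[Si](C)(C)C | intermediate
24 | [(2E)-5-iodopent-2-en-2-yl]trimethylsilane | ICC/C=C(\C)[Si](C)(C)C | intermediate
25 | triphenyl[(3E)-4-(trimethylsilyl)pent-3-en-1-yl]phosphonium iodide (fragment C) | C[Si](C)(C)/C(C)=C/CC[P+](c1ccccc1)(c1ccccc1)c1ccccc1.[I-] | intermediate
26 | triphenyl[(3E)-4-(trimethylsilyl)pent-3-en-1-ylidene]-λ5-phosphane | C[Si](C)(C)/C(C)=C/CC=P(c1ccccc1)(c1ccccc1)c1ccccc1 | intermediate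
27 | tert-butyl{[(2E,5R,6Z,9E)-2-iodo-6-methyl-10-(trimethylsilyl)undeca-2,6,9-trien-5-yl]oxy}dimethylsilane (fragment BC) | C/C(I)=C\C[C@@H](O[Si](C)(C)C(C)(C)C)/C(C)=C\C/C=C(\C)[Si](C)(C)C | intermediate
28 | {(3R)-5,5-dimethoxy-3-(3-methoxy-3-oxoprop-1-en-2-yl)pentyl}(iodo)zinc | I[Zn]CC[C@@H](CC(OC)OC)C(=C)C(=O)OC | intermediate
29 | methyl 2-[(3S,6E,9R,10Z,13E)-9-[(tert-butyldimethylsilyl)oxy]-1,1-dimethoxy-6,10-dimethyl-14-(trimethylsilyl)pentadeca-6,10,13-trien-3-yl]prop-2-enoate | COC(=O)C(=C)[C@H](CC(OC)OC)CC/C(C)=C/C[C@@H](O[Si](C)(C)C(C)(C)C)/C(C)=C\C/C=C(\C)[Si](C)(C)C | intermediate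
30 | methyl 2-[(3S,6E,9R,10Z,13E)-9-[(tert-butyldimethylsilyl)oxy]-14-iodo-1,1-dimethoxy-6,10-dimethylpentadeca-6,10,13-trien-3-yl]prop-2-enoate | COC(=O)C(=C)[C@H](CC(OC)OC)CC/C(C)=C/C[C@@H](O[Si](C)(C)C(C)(C)C)/C(C)=C\C/C=C(\C)I | intermediate
31 | methyl 2-[(3S)-5-{(2R,3R)-3-[(2R,3Z,6E)-2-[(tert-butyldimethylsilyl)oxy]-7-iodo-3-methylocta-3,6-dien-1-yl]-2-methyloxiran-2-yl}-1,1-dimethoxypentan-3-yl]prop-2-enoate | COC(=O)C(=C)[C@H](CC(OC)OC)CC[C@@]1(C)O[C@@H]1C[C@@H](O[Si](C)(C)C(C)(C)C)/C(C)=C\C/C=C(\C)I | intermediate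
32 | 2-[(3S)-5-{(2R,3R)-3-[(2R,3Z,6E)-2-[(tert-butyldimethylsilyl)oxy]-7-iodo-3-methylocta-3,6-dien-1-yl]-2-methyloxiran-2-yl}-1,1-dimethoxypentan-3-yl]prop-2-enoic acid | OC(=O)C(=C)[C@H](CC(OC)OC)CC[C@@]1(C)O[C@@H]1C[C@@H](O[Si](C)(C)C(C)(C)C)/C(C)=C\C/C=C(\C)I | intermediate
33 | (4S,7S)-7-[(1R,3R,4Z,7E)-3-[(tert-butyldimethylsilyl)oxy]-1-hydroxy-8-iodo-4-methylnona-4,7-dien-1-yl]-4-(2,2-dimethoxyethyl)-7-methyl-3-methylideneoxepan-2-one | C=C1C(=O)O[C@@](C)(CC[C@H]1CC(OC)OC)[C@H](O)C[C@@H](O[Si](C)(C)C(C)(C)C)/C(C)=C\C/C=C(\C)I | intermediate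
34 | (1R,3R,4Z,7E)-3-[(tert-butyldimethylsilyl)oxy]-1-[(4S,7S)-4-(2,2-dimethoxyethyl)-7-methyl-3-methylidene-2-oxooxepan-7-yl]-8-iodo-4-methylnona-4,7-dien-1-yl acetate | C=C1C(=O)O[C@@](C)(CC[C@H]1CC(OC)OC)[C@H](OC(C)=O)C[C@@H](O[Si](C)(C)C(C)(C)C)/C(C)=C\C/C=C(\C)I | intermediate
35 | (1R,3R,4Z,7E)-3-[(tert-butyldimethylsilyl)oxy]-8-iodo-4-methyl-1-[(4S,7S)-7-methyl-3-methylidene-2-oxo-4-(2-oxoethyl)oxepan-7-yl]nona-4,7-dien-1-yl acetate | C=C1C(=O)O[C@@](C)(CC[C@H]1CC=O)[C@H](OC(C)=O)C[C@@H](O[Si](C)(C)C(C)(C)C)/C(C)=C\C/C=C(\C)I | intermediate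
36 | (1S,4S,5R,7R,13R,8Z,11E)-5-acetoxy-7-[(tert-butyldimethylsilyl)oxy]-13-hydroxycembra-8,11,15(16)-trien-17,4-olide | C=C1C(=O)O[C@@]2(C)CC[C@H]1C[C@@H](O)/C(C)=C/C/C=C(/C)[C@H](O[Si](C)(C)C(C)(C)C)C[C@H]2OC(C)=O | intermediate
37 | (1S,4S,5R,7R,13R,8Z,11E)-5-acetoxy-7,13-dihydroxycembra-8,11,15(16)-trien-17,4-olide (CNP0183491.2) | C=C1C(=O)O[C@@]2(C)CC[C@H]1C[C@@H](O)/C(C)=C/C/C=C(/C)[C@H](O)C[C@H]2OC(C)=O | target

**Step count**
Total steps: 27. Longest linear sequence: 17 (steps 1–8, then 19–27, from 1).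

**Three steps most likely to fail, with fallbacks**

Step 21 (site-selective epoxidation of C4=C5 in tetraene 30). If the Z-olefin or the alkenyl iodide competes, the epoxide is installed before the skipped diene exists. This fallback sets out from 28, 17 and 20 and returns at 32. Negishi coupling of 28 with 17 (PdCl2(dppf), THF/DMA) gives methyl 2-[(3S,6E,9R)-9-[(tert-butyldimethylsilyl)oxy]-1,1-dimethoxy-6-methyl-10-oxoundec-6-en-3-yl]prop-2-enoate F1, which has a single electron-rich olefin. Shi epoxidation as in step 21 gives methyl 2-[(3S)-5-{(2R,3R)-3-[(2R)-2-[(tert-butyldimethylsilyl)oxy]-3-oxobutyl]-2-methyloxiran-2-yl}-1,1-dimethoxypentan-3-yl]prop-2-enoate F2. Me3SnOH in 1,2-dichloroethane at 60 °C gives the corresponding prop-2-enoic acid F3 without epimerizing the α-silyloxy ketone. In parallel, 20 is converted with I2, PPh3 and imidazole to (2E)-2,5-diiodopent-2-ene F4, then with PPh3 to [(3E)-4-iodopent-3-en-1-yl]triphenylphosphonium iodide F5, which NaN(SiMe3)2 deprotonates to [(3E)-4-iodopent-3-en-1-ylidene]triphenyl-λ5-phosphane F6. Z-selective Wittig reaction of excess F6 with the sodium carboxylate of F3 gives 32 directly; the carboxylate is not a Michael acceptor and no silicon–iodine exchange is needed.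

Step 23 (7-exo epoxide-opening lactonization). If rearrangement or oligomerization outruns ring closure, the C4–O bond is made by water and the lactone by esterification. This fallback sets out from 32 and returns at 35. Dilute HClO4 in THF/H2O at 0 °C hydrates the epoxide at the tertiary carbon with inversion and also unmasks the aldehyde, giving 2-[(3S,6S,7R,9R,10Z,13E)-9-[(tert-butyldimethylsilyl)oxy]-6,7-dihydroxy-14-iodo-6,10-dimethyl-1-oxopentadeca-10,13-dien-3-yl]prop-2-enoic acid F7. Ac2O in pyridine at 0 °C acetylates only the secondary C5 hydroxyl, giving 2-[(3S,6S,7R,9R,10Z,13E)-7-acetoxy-9-[(tert-butyldimethylsilyl)oxy]-6-hydroxy-14-iodo-6,10-dimethyl-1-oxopentadeca-10,13-dien-3-yl]prop-2-enoic acid F8. Shiina lactonization (2-methyl-6-nitrobenzoic anhydride, DMAP, toluene, high dilution) closes the ε-lactone on the tertiary C4 hydroxyl with retention and gives 35.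

Step 26 (configuration at C13 in the macrocyclization). If the ring closure favours the 13S epimer, the carbinol is reset by reagent control. This fallback sets out from 35 and returns at 36. The epimer mixture from the CrCl2/NiCl2 closure is oxidized with MnO2 in CH2Cl2 to (1S,4S,5R,7R,8Z,11E)-5-acetoxy-7-[(tert-butyldimethylsilyl)oxy]-13-oxocembra-8,11,15(16)-trien-17,4-olide F9. Reduction with (S)-2-methyl-CBS-oxazaborolidine and catecholborane in toluene at −78 °C (alkenyl as the large group) gives the 13R alcohol 36.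

**Further compounds**
F1 | step 21 | methyl 2-[(3S,6E,9R)-9-[(tert-butyldimethylsilyl)oxy]-1,1-dimethoxy-6-methyl-10-oxoundec-6-en-3-yl]prop-2-enoate | COC(=O)C(=C)[C@H](CC(OC)OC)CC/C(C)=C/C[C@@H](O[Si](C)(C)C(C)(C)C)C(C)=O
F2 | step 21 | methyl 2-[(3S)-5-{(2R,3R)-3-[(2R)-2-[(tert-butyldimethylsilyl)oxy]-3-oxobutyl]-2-methyloxiran-2-yl}-1,1-dimethoxypentan-3-yl]prop-2-enoate | COC(=O)C(=C)[C@H](CC(OC)OC)CC[C@@]1(C)O[C@@H]1C[C@@H](O[Si](C)(C)C(C)(C)C)C(C)=O
F3 | step 21 | 2-[(3S)-5-{(2R,3R)-3-[(2R)-2-[(tert-butyldimethylsilyl)oxy]-3-oxobutyl]-2-methyloxiran-2-yl}-1,1-dimethoxypentan-3-yl]prop-2-enoic acid | OC(=O)C(=C)[C@H](CC(OC)OC)CC[C@@]1(C)O[C@@H]1C[C@@H](O[Si](C)(C)C(C)(C)C)C(C)=O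
F4 | step 21 | (2E)-2,5-diiodopent-2-ene | C/C(I)=C\CCI
F5 | step 21 | [(3E)-4-iodopent-3-en-1-yl]triphenylphosphonium iodide | C/C(I)=C\CC[P+](c1ccccc1)(c1ccccc1)c1ccccc1.[I-]
F6 | step 21 | [(3E)-4-iodopent-3-en-1-ylidene]triphenyl-λ5-phosphane | C/C(I)=C\CC=P(c1ccccc1)(c1ccccc1)c1ccccc1
F7 | step 23 | 2-[(3S,6S,7R,9R,10Z,13E)-9-[(tert-butyldimethylsilyl)oxy]-6,7-dihydroxy-14-iodo-6,10-dimethyl-1-oxopentadeca-10,13-dien-3-yl]prop-2-enoic acid | OC(=O)C(=C)[C@H](CC=O)CC[C@](C)(O)[C@H](O)C[C@@H](O[Si](C)(C)C(C)(C)C)/C(C)=C\C/C=C(\C)I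
F8 | step 23 | 2-[(3S,6S,7R,9R,10Z,13E)-7-acetoxy-9-[(tert-butyldimethylsilyl)oxy]-6-hydroxy-14-iodo-6,10-dimethyl-1-oxopentadeca-10,13-dien-3-yl]prop-2-enoic acid | OC(=O)C(=C)[C@H](CC=O)CC[C@](C)(O)[C@H](OC(C)=O)C[C@@H](O[Si](C)(C)C(C)(C)C)/C(C)=C\C/C=C(\C)I
F9 | step 26 | (1S,4S,5R,7R,8Z,11E)-5-acetoxy-7-[(tert-butyldimethylsilyl)oxy]-13-oxocembra-8,11,15(16)-trien-17,4-olide | C=C1C(=O)O[C@@]2(C)CC[C@H]1CC(=O)/C(C)=C/C/C=C(/C)[C@H](O[Si](C)(C)C(C)(C)C)C[C@H]2OC(C)=O
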